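The data were generated by integration with constants of no real substance; noise was put on by code.

If the peak share of target falls as the charge of substrate rises, the useful number is the fraction of that share kept, not the fraction lost.

| flask | substrate | reagent in the second phase | remark | time | volume of the second phase over the first |
|---|---|---|---|---|---|
| violet | 0.13 M (fed, over 3.0 h) | 0.286 M | run made earlier; the fed solution adds 0.50 times the starting volume |  |  |
| red | 0.52 M (fed, over 3.0 h) | 0.286 M | run made earlier; the fed solution adds 0.50 times the starting volume |  |  |
| grey | 0.26 M (fed, over 3.0 h) | 0.43 M | run made earlier; the fed solution adds 0.50 times the starting volume |  |  |
| flask | 0.26 M (fed, over 3.0 h) | 0.286 M | the fed solution adds 0.50 times the starting volume | 40 h | 0.50 |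

| run | time / h | target / % |
|---|---|---|
| violet | 1.00 | 0 |
| violet | 2.00 | 16 |
| violet | 4.00 | 19 |
| violet | 8.00 | 15 |
| violet | 12.0 | 4 |
| violet | 25.0 | 2 |
| red | 1.00 | 3 |
| red | 2.00 | 8 |
| red | 4.00 | 8 |
| red | 8.00 | 5 |
| red | 12.0 | 5 |
| red | 25.0 | 0 |
| grey | 1.00 | 6 |
| grey | 2.50 | 16 |
| grey | 5.00 | 21 |
| grey | 12.0 | 8 |
| grey | 25.0 | 0 |

(each reading ± 2 percentage points)

- a species is counted by the substrate in it: one idle adduct counts as two
- amounts and yields of target count product in the second phase and idle adduct too
- charges are per starting volume, the dose included; the dosed solution carries all of it
- in the second phase: reagent in the second phase, product in the second phase; everything else is in the first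
- charges count per volume of the first phase; a concentration in a rate is the amount of a species over the volume of its own phase; every rate counts per litre of the first phase
- the numbers in the tables scatter with a standard deviation of 2 percentage points
- steps thought possible: target <-> product in the second phase; substrate + reagent in the reaction phase -> target; target -> decomposed product; substrate + target <-> idle adduct; target -> over-reaction product; reagent in the reaction phase <-> reagent in the second phase
- the earlier runs hold the two phases in the same ratio of volumes as the flask asked about
- in an amount of target, one idle adduct counts as one target
- percentages count the whole charge, also what has not yet gone in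

1. when, up to 40 h, the flask holds most target
2. the amount of target, in percent of the substrate charged, at that time

At equal reagent, the violet run peaks at a reading of 19% and the red run at 8%, and the charge goes from 0.13 M to 0.52 M, which is two doublings. Taken evenly, each doubling keeps 0.649 of the peak share: this fraction kept per doubling is the square root of the red peak over the violet peak, and it carries their scatter of 2 percentage points.

The flask, at 0.26 M, lies one doubling above violet with the same reagent, so the violet peak serves as a roof and the red peak as a first floor. This reckoning then raises the floor to the violet peak times the fraction kept, 12.3%, on the assumption that the fall steepens as the charge rises. The grey run has the flask's charge of substrate but more reagent, and its peak reading of 21% stands higher than the violet peak, so it does not lower the roof. The violet peak reading stands at 4.00 h and the grey one at 5.00 h, both after the feed ends at 3.0 h, so this reckoning puts the flask's peak time between those two.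

The forecast gives 15% at 4.5 h, and calls itself “empirical interpolation, not a fitted mechanism”. Its share stands inside the bracket, higher than the floor and lower than the roof.

The flask holds most target at 4.54 h, with 14.7%, which is also higher than the floor and lower than the roof.

    target ⇌ product in the second phase, rate k1*([target] - [product in the second phase]/K1) per volume of the first phase (partition coefficient = 0.400, kL = 0.0660 h⁻¹)
    substrate + reagent in the reaction phase → target (k = 32.0 L mol⁻¹ h⁻¹)
    target → decomposed product (k = 0.0240 h⁻¹)
    substrate + target ⇌ idle adduct, settled at all times (K = 1.30 L mol⁻¹)
    target → over-reaction product (k = 0.630 h⁻¹)
    reagent in the reaction phase ⇌ reagent in the second phase, rate k6*([reagent in the reaction phase] - [reagent in the second phase]/K6) per volume of the first phase (partition coefficient = 9.40, kL = 0.380 h⁻¹)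

The fraction kept now starts from the flask's own peak. A neighbour flask charged with 0.65 M of substrate, the rest held, lies 1.32 doublings above the flask. Multiplying 14.7% by the fraction kept, raised to that power, gives 8.28%. Past the flask's charge, the same assumption of a steepening fall turns this figure into a roof. The neighbour flask holds less target than that roof, reaching 7.30% at its best.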